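**Retrosynthetic overview**

1. Numbering: 1,2-dioxane O1, O2, C3 (carries the propanoate, whose α-carbon is C2), C4, C5, C6 (carries CH3); C1' is the carbinol carbon of the cyclohexane. Target ⇒ Wharton transposition of a ring epoxy aldehyde ⇒ Sharpless epoxidation of a 2-(hydroxymethyl)cyclohexene ⇒ diimide reduction ⇒ Sonogashira union of a 6-ethynyl-1,2-dioxane ester with a cyclohexenyl triflate.
2. 6-Ethynyl dioxane ⇒ (key) C3–C4 bond by 6-exo-trig closure of a primary C4 radical onto C3 of an alkenyl peroxide C6–O1–O2–C3H=C2(CH3)–CO2Me, then hydrogen transfer to C2. The ring, C3 and C2 arise in one event, both centres relayed from C6.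
3. Enabling feature: C6 is a quaternary, peroxide-bearing carbon with two two-carbon arms. The C5–C4 arm is the radical tether; the other arm is kept as an sp-hybridised ethynyl group, slim enough to sit axial in the chair (so C3 forms cis to it) and later the coupling handle. O2 on C3 of a push-pull alkene makes C3 the radical acceptor.
4. Radical precursor ⇒ tertiary silyl peroxide with a C4 iodide plus the enol tosylate of methyl 2-formylpropanoate ⇒ oxetane perhydrolysis (inversion at C6) ⇒ Sharpless epoxidation and hydride opening of (E)-3-methylpent-2-en-4-yn-1-ol. C6 and C1' come from two catalytic asymmetric epoxidations.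
5. Order of rings: oxetane (temporary) → 1,2-dioxane (key step) → cyclohexene (brought in preformed) → ring epoxide (temporary, opened in the last step).

Key step: step 8

Assumption: alkenyl peroxides have a weak O–O bond and are taken to be unstable above about −20 °C, so the alkenyl peroxide of the key step is generated and consumed cold and is never isolated.

**Route**

Step 1
Reactants: 1 (2E)-3-methylpent-2-en-4-yn-1-ol
Product: 2 [(2R,3R)-3-ethynyl-3-methyloxiran-2-yl]methanol
Conditions: Ti(OiPr)4 (10 mol %), D-(−)-diethyl tartrate (12 mol %), t-BuOOH, 4 Å MS, CH2Cl2, −20 °C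
Reagents that add atoms: tert-butyl hydroperoxide, CC(C)(C)OO
Why: Sharpless asymmetric epoxidation of conjugated enynols is well precedented, and the D-(−)-tartrate ligand should deliver oxygen to the face that gives the (2R,3R)-epoxide, whose quaternary carbon becomes C6 of the dioxane.

Step 2
Reactants: 2 [(2R,3R)-3-ethynyl-3-methyloxiran-2-yl]methanol
Product: 3 (3S)-3-methylpent-4-yne-1,3-diol
Conditions: NaAlH2(OCH2CH2OMe)2 (1.2 equiv), THF, −20 to 0 °C; aq. potassium sodium tartrate
Reagents that add atoms: none
Why: Hydroxyl-directed hydride delivery from the alkoxyaluminate opens 2,3-epoxy alcohols at C2 to give 1,3-diols, so the C–O bond at the quaternary centre and its configuration stay untouched, and with little excess hydride at low temperature the alkyne should survive.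

Step 3
Reactants: 3 (3S)-3-methylpent-4-yne-1,3-diol
Product: 5 (2S)-2-ethynyl-2-methyloxetane, via primary monotosylate 4 (not isolated)
Conditions: TsCl, Et3N, DMAP (cat.), CH2Cl2, 0 °C; then KOtBu, THF, 0 °C to rt
Reagents that add atoms: none
Why: The primary hydroxyl is sulfonylated selectively and the tertiary alkoxide then closes the oxetane by a 4-exo-tet Williamson etherification in which no bond to the stereocentre is broken.

Step 4
Reactants: 5 (2S)-2-ethynyl-2-methyloxetane
Product: 6 (3R)-3-hydroperoxy-3-methylpent-4-yn-1-ol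
Conditions: H2O2 (anhydrous, in Et2O, excess), Me3SiOTf (cat.), Et2O, −78 to 0 °C
Reagents that add atoms: hydrogen peroxide, OO
Why: Lewis acid-promoted perhydrolysis of 2,2-disubstituted oxetanes is a known route to tertiary 3-hydroperoxy alcohols and proceeds by backside attack of hydrogen peroxide on the activated ring, so the quaternary centre should be inverted to (R), the electron-withdrawing ethynyl group discouraging a free cation.

Step 5
Reactants: 6 (3R)-3-hydroperoxy-3-methylpent-4-yn-1-ol
Product: 7 (3R)-3-methyl-3-[(triethylsilyl)peroxy]pent-4-yn-1-ol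
Conditions: Et3SiCl (1.0 equiv), DBU (1.0 equiv), CH2Cl2, −78 °C
Reagents that add atoms: chlorotriethylsilane, CC[Si](Cl)(CC)CC
Why: Silylation of hydroperoxides is standard, and with one equivalent of amidine base only the more acidic O–O–H group (pKa near 13 against 16 for the alcohol) is ionised, so the peroxide anion should be silylated in preference to the neutral primary alcohol.

Step 6
Reactants: 7 (3R)-3-methyl-3-[(triethylsilyl)peroxy]pent-4-yn-1-ol
Product: 8 triethyl{[(3R)-1-iodo-3-methylpent-4-yn-3-yl]peroxy}silane
Conditions: PPh3 and I2 (premixed), imidazole, CH2Cl2, 0 °C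
Reagents that add atoms: iodine, I-I
Why: Appel-type iodination of the primary alcohol with premixed PPh3 and iodine leaves no free phosphine to reduce the O–O bond and does not touch the stereocentre.

Step 7
Reactants: 9 methyl 2-methyl-3-oxopropanoate
Product: 10 methyl (2E)-2-methyl-3-[(4-methylbenzenesulfonyl)oxy]prop-2-enoate
Conditions: TsCl, Et3N, N-methylimidazole (cat.), CH2Cl2, 0 °C
Reagents that add atoms: 4-methylbenzenesulfonyl chloride, Cc1ccc(cc1)S(=O)(=O)Cl
Why: O-Sulfonylation of the enol form of an α-formyl ester is a known route to β-sulfonyloxy acrylates, and the alkene geometry is of no consequence because the later vinylic substitution is stereoconvergent.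

Step 8
Reactants: 8 triethyl{[(3R)-1-iodo-3-methylpent-4-yn-3-yl]peroxy}silane and 10 methyl (2E)-2-methyl-3-[(4-methylbenzenesulfonyl)oxy]prop-2-enoate
Product: 12 methyl (2S)-2-[(3S,6R)-6-ethynyl-6-methyl-1,2-dioxan-3-yl]propanoate, via iodo alkenyl peroxide 11 (not isolated)
Conditions: Bu4NF (1.0 equiv), THF–CH2Cl2, −78 to −40 °C; then (Me3Si)3SiH (1.1 equiv), Et3B (0.2 equiv), air, toluene (high dilution), −40 to −30 °C
Reagents that add atoms: none
Why: Proposed new method: fluoride frees the tertiary peroxide anion of 8, which displaces tosylate from 10 by addition–elimination to give the alkenyl peroxide 11; a silyl radical then abstracts iodine, the primary C4 radical adds to the peroxide-bearing alkene carbon C3, and the α-ester radical formed at C2 takes hydrogen from the silane. The closest known reaction types are the 6-exo radical cyclisation of β-alkoxyacrylates to 2,6-disubstituted tetrahydropyrans and the vinylic substitution of β-sulfonyloxyacrylates by oxygen nucleophiles, and what is new is the peroxide oxygen on the acceptor alkene. The 1,2-dioxane closes by 6-exo-trig C–C bond formation through a chair transition state. C3 is controlled by C6, because the acrylate arm lies equatorial while the slim sp-hybridised ethynyl group, with a much smaller A value than methyl and a favourable n(O1)→σ*(C6–C) interaction, takes the axial site, so the side chain forms cis to ethynyl and C3 becomes (S). C2 is controlled by C3 through the exocyclic effect of a ring stereocentre next to an ester-substituted radical, in which the C3–H bond eclipses the ester, O2 turns toward the methyl group and the silane attacks anti to C4, giving the 2,3-anti (2S) isomer. The step needs ring closure to outrun O–O homolysis of 11, closure of the peroxide anion onto the iodide, direct reduction of the C4 radical and attack of the C2 radical on the O–O bond, and low temperature, low silane concentration, the geminal substitution at C6 and the polarity-matched hydrogen transfer to the electrophilic C2 radical should secure this.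

Step 9
Reactants: 13 2,2-dimethylcyclohexan-1-one
Product: 14 methyl 3,3-dimethyl-2-oxocyclohexane-1-carboxylate
Conditions: NaH, (MeO)2CO, THF, reflux; aq. HCl
Reagents that add atoms: dimethyl carbonate, COC(=O)OC
Why: Claisen-type C-acylation of the ketone enolate by dimethyl carbonate at its only enolisable position is a standard synthesis of cyclic β-keto esters.

Step 10
Reactants: 14 methyl 3,3-dimethyl-2-oxocyclohexane-1-carboxylate
Product: 15 methyl 3,3-dimethyl-2-[(trifluoromethanesulfonyl)oxy]cyclohex-1-ene-1-carboxylate
Conditions: NaH, Tf2O, Et2O, 0 °C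
Reagents that add atoms: trifluoromethanesulfonic anhydride, FC(F)(F)S(=O)(=O)OS(=O)(=O)C(F)(F)F
Why: O-Triflation of the sodium enolate of a β-keto ester gives the enol triflate, and only one regioisomer is possible because the other α-carbon is quaternary.

Step 11
Reactants: 15 methyl 3,3-dimethyl-2-[(trifluoromethanesulfonyl)oxy]cyclohex-1-ene-1-carboxylate
Product: 16 2-(hydroxymethyl)-6,6-dimethylcyclohex-1-en-1-yl trifluoromethanesulfonate
Conditions: i-Bu2AlH (2.2 equiv), CH2Cl2, −78 °C
Reagents that add atoms: none
Why: i-Bu2AlH reduces the conjugated ester to the allylic alcohol at −78 °C while the enol triflate is inert to the hydride.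

Step 12
Reactants: 12 methyl (2S)-2-[(3S,6R)-6-ethynyl-6-methyl-1,2-dioxan-3-yl]propanoate and 16 2-(hydroxymethyl)-6,6-dimethylcyclohex-1-en-1-yl trifluoromethanesulfonate
Product: 17 methyl (2S)-2-[(3S,6R)-6-{[2-(hydroxymethyl)-6,6-dimethylcyclohex-1-en-1-yl]ethynyl}-6-methyl-1,2-dioxan-3-yl]propanoate
Conditions: Pd(PPh3)4 (5 mol %), CuI (10 mol %), i-Pr2NH, THF, rt
Reagents that add atoms: none
Why: Sonogashira coupling of a terminal alkyne with an enol triflate runs at room temperature under conditions that dialkyl peroxides and β-peroxy esters are known to tolerate, and it touches no stereocentre.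

Step 13
Reactants: 17 methyl (2S)-2-[(3S,6R)-6-{[2-(hydroxymethyl)-6,6-dimethylcyclohex-1-en-1-yl]ethynyl}-6-methyl-1,2-dioxan-3-yl]propanoate
Product: 18 methyl (2S)-2-[(3S,6S)-6-{2-[2-(hydroxymethyl)-6,6-dimethylcyclohex-1-en-1-yl]ethyl}-6-methyl-1,2-dioxan-3-yl]propanoate (6S only through a change of CIP priority, no change in space)
Conditions: KO2CN=NCO2K (excess, in portions), AcOH, MeOH–CH2Cl2, 0 °C to rt
Reagents that add atoms: none
Why: Diimide reduces alkynes and disubstituted alkenes but neither tetrasubstituted alkenes nor O–O bonds, so the alkyne should be taken down to the ethylene bridge while the ring alkene, the peroxide and the ester survive.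

Step 14
Reactants: 18 methyl (2S)-2-[(3S,6S)-6-{2-[2-(hydroxymethyl)-6,6-dimethylcyclohex-1-en-1-yl]ethyl}-6-methyl-1,2-dioxan-3-yl]propanoate
Product: 19 methyl (2S)-2-[(3S,6R)-6-{2-[(1S,6S)-6-(hydroxymethyl)-2,2-dimethyl-7-oxabicyclo[4.1.0]heptan-1-yl]ethyl}-6-methyl-1,2-dioxan-3-yl]propanoate
Conditions: Ti(OiPr)4, L-(+)-diethyl tartrate, t-BuOOH, 4 Å MS, CH2Cl2, −20 °C
Reagents that add atoms: tert-butyl hydroperoxide, CC(C)(C)OO
Why: Sharpless asymmetric epoxidation of a tetrasubstituted primary allylic alcohol is reagent-controlled, and L-(+)-tartrate should place the oxygen on the face that makes the future carbinol carbon (S), independently of the remote dioxane stereocentres.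

Step 15
Reactants: 19 methyl (2S)-2-[(3S,6R)-6-{2-[(1S,6S)-6-(hydroxymethyl)-2,2-dimethyl-7-oxabicyclo[4.1.0]heptan-1-yl]ethyl}-6-methyl-1,2-dioxan-3-yl]propanoate
Product: 20 methyl (2S)-2-[(3S,6R)-6-{2-[(1S,6R)-6-formyl-2,2-dimethyl-7-oxabicyclo[4.1.0]heptan-1-yl]ethyl}-6-methyl-1,2-dioxan-3-yl]propanoate
Conditions: Dess–Martin periodinane, NaHCO3, CH2Cl2, 0 °C
Reagents that add atoms: none
Why: Dess–Martin oxidation of a primary 2,3-epoxy alcohol to the epoxy aldehyde is mild, buffered and non-reducing, so the peroxide, the epoxide and the ester should be untouched.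

Step 16
Reactants: 20 methyl (2S)-2-[(3S,6R)-6-{2-[(1S,6R)-6-formyl-2,2-dimethyl-7-oxabicyclo[4.1.0]heptan-1-yl]ethyl}-6-methyl-1,2-dioxan-3-yl]propanoate
Product: 21 methyl (2S)-2-[(3S,6R)-6-{2-[(1S)-1-hydroxy-2,2-dimethyl-6-methylidenecyclohexyl]ethyl}-6-methyl-1,2-dioxan-3-yl]propanoate
Conditions: N2H4·H2O, AcOH (cat.), MeOH, 0 °C
Reagents that add atoms: none
Why: In the Wharton transposition the hydrazone of the α,β-epoxy aldehyde opens the epoxide and loses nitrogen from the alkenyl diazene, which gives the exocyclic methylene and the tertiary alcohol with the C–O bond set in step 14 left intact, so the carbinol carbon is (S).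

**Compound list**

1 | (2E)-3-methylpent-2-en-4-yn-1-ol | C#C/C(C)=C/CO | starting material
2 | [(2R,3R)-3-ethynyl-3-methyloxiran-2-yl]methanol | C#C[C@]1(C)[C@@H](CO)O1 | intermediate
3 | (3S)-3-methylpent-4-yne-1,3-diol | C#C[C@](O)(C)CCO | intermediate
4 | (3S)-3-hydroxy-3-methylpent-4-yn-1-yl 4-methylbenzenesulfonate | C#C[C@](O)(C)CCOS(=O)(=O)c1ccc(C)cc1 | intermediate
5 | (2S)-2-ethynyl-2-methyloxetane | C#C[C@]1(C)CCO1 | intermediate
6 | (3R)-3-hydroperoxy-3-methylpent-4-yn-1-ol | C#C[C@@](OO)(C)CCO | intermediate
7 | (3R)-3-methyl-3-[(triethylsilyl)peroxy]pent-4-yn-1-ol | C#C[C@@](OO[Si](CC)(CC)CC)(C)CCO | intermediate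
8 | triethyl{[(3R)-1-iodo-3-methylpent-4-yn-3-yl]peroxy}silane | C#C[C@@](OO[Si](CC)(CC)CC)(C)CCI | intermediate
9 | methyl 2-methyl-3-oxopropanoate | COC(=O)C(C)C=O | starting material
10 | methyl (2E)-2-methyl-3-[(4-methylbenzenesulfonyl)oxy]prop-2-enoate | COC(=O)/C(C)=C/OS(=O)(=O)c1ccc(C)cc1 | intermediate
11 | methyl (2E)-3-{[(3R)-1-iodo-3-methylpent-4-yn-3-yl]peroxy}-2-methylprop-2-enoate | C#C[C@@](OO/C=C(\C)C(=O)OC)(C)CCI | intermediate
12 | methyl (2S)-2-[(3S,6R)-6-ethynyl-6-methyl-1,2-dioxan-3-yl]propanoate | C#C[C@@]1(C)CC[C@@H]([C@H](C)C(=O)OC)OO1 | intermediate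
13 | 2,2-dimethylcyclohexan-1-one | CC1(C)CCCCC1=O | starting material
14 | methyl 3,3-dimethyl-2-oxocyclohexane-1-carboxylate | COC(=O)C1CCCC(C)(C)C1=O | intermediate
15 | methyl 3,3-dimethyl-2-[(trifluoromethanesulfonyl)oxy]cyclohex-1-ene-1-carboxylate | COC(=O)C1=C(OS(=O)(=O)C(F)(F)F)C(C)(C)CCC1 | intermediate
16 | 2-(hydroxymethyl)-6,6-dimethylcyclohex-1-en-1-yl trifluoromethanesulfonate | OCC1=C(OS(=O)(=O)C(F)(F)F)C(C)(C)CCC1 | intermediate
17 | methyl (2S)-2-[(3S,6R)-6-{[2-(hydroxymethyl)-6,6-dimethylcyclohex-1-en-1-yl]ethynyl}-6-methyl-1,2-dioxan-3-yl]propanoate | OCC1=C(C#C[C@@]2(C)CC[C@@H]([C@H](C)C(=O)OC)OO2)C(C)(C)CCC1 | intermediate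
18 | methyl (2S)-2-[(3S,6S)-6-{2-[2-(hydroxymethyl)-6,6-dimethylcyclohex-1-en-1-yl]ethyl}-6-methyl-1,2-dioxan-3-yl]propanoate | OCC1=C(CC[C@@]2(C)CC[C@@H]([C@H](C)C(=O)OC)OO2)C(C)(C)CCC1 | intermediate
19 | methyl (2S)-2-[(3S,6R)-6-{2-[(1S,6S)-6-(hydroxymethyl)-2,2-dimethyl-7-oxabicyclo[4.1.0]heptan-1-yl]ethyl}-6-methyl-1,2-dioxan-3-yl]propanoate | OC[C@@]12CCCC(C)(C)[C@]1(CC[C@@]3(C)CC[C@@H]([C@H](C)C(=O)OC)OO3)O2 | intermediate
20 | methyl (2S)-2-[(3S,6R)-6-{2-[(1S,6R)-6-formyl-2,2-dimethyl-7-oxabicyclo[4.1.0]heptan-1-yl]ethyl}-6-methyl-1,2-dioxan-3-yl]propanoate | O=C[C@@]12CCCC(C)(C)[C@]1(CC[C@@]3(C)CC[C@@H]([C@H](C)C(=O)OC)OO3)O2 | intermediate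
21 | methyl (2S)-2-[(3S,6R)-6-{2-[(1S)-1-hydroxy-2,2-dimethyl-6-methylidenecyclohexyl]ethyl}-6-methyl-1,2-dioxan-3-yl]propanoate | C=C1CCCC(C)(C)[C@@]1(O)CC[C@@]1(C)CC[C@@H]([C@H](C)C(=O)OC)OO1 | target

**Step count and risks**

Total step count: 16. Longest linear sequence: 12 steps (1, 2, 3, 4, 5, 6, 8, 12, 13, 14, 15, 16); steps 7 and 9–11 make the two partners.

Steps most likely to fail:

Step 8 (bears the label). What may go wrong: loss of the alkenyl peroxide by O–O homolysis; ring closure of the freed peroxide anion onto the primary iodide before it is vinylated; reduction of the C4 radical before it cyclises; too little facial control at C3. The fallback closes the ring through the O2–C3 bond by conjugate addition of the hydroperoxide, using known reaction types only. It sets out from 8. Radical vinyl transfer to the primary iodide with methyl (2E)-2-methyl-3-(tributylstannyl)prop-2-enoate ((Bu3Sn)2 cat., light, benzene, rt; addition of the C4 radical, then loss of a stannyl radical) should give methyl (2E,6R)-2,6-dimethyl-6-[(triethylsilyl)peroxy]oct-2-en-7-ynoate F1. Bu4NF in THF at 0 °C then frees the peroxide anion, which adds 6-exo-trig to the enoate (intramolecular peroxy-Michael addition, the classical closure for 1,2-dioxane propanoates), and the route is rejoined at 12. Control at C3 and C2 is expected to be weaker on this path, so 12 would have to be separated from its epimers by chromatography.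

Step 16. What may go wrong: reduction of the O–O bond or hydrazinolysis of the methyl ester by hydrazine before the hydrazone fragments. The fallback is the known radical opening of 2,3-epoxy iodides to transposed allylic alcohols. It sets out from 19. Premixed PPh3 and iodine with imidazole should give methyl (2S)-2-[(3S,6R)-6-{2-[(1S,6R)-6-(iodomethyl)-2,2-dimethyl-7-oxabicyclo[4.1.0]heptan-1-yl]ethyl}-6-methyl-1,2-dioxan-3-yl]propanoate F2. (Me3Si)3SiH with Et3B and air at 0 °C then generates the oxiranylcarbinyl radical, whose C–O bond opens to the tertiary alkoxy radical and the exocyclic alkene; hydrogen transfer gives 21 directly, with the carbinol C–O bond untouched.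

Step 5. What may go wrong: loss of chemoselectivity, with silylation of the primary alcohol competing with that of the hydroperoxide. The fallback protects both groups and releases one. It sets out from 6. Et3SiCl (2.5 equiv) and imidazole should give triethyl{[(3R)-3-methyl-1-[(triethylsilyl)oxy]pent-4-yn-3-yl]peroxy}silane F3. Brief methanolysis with pyridinium tosylate at 0 °C should then cleave the unhindered primary silyl ether faster than the hindered, less basic silyl peroxide, and the route is rejoined at 7.

**Further compounds**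

F1 | step 8 | methyl (2E,6R)-2,6-dimethyl-6-[(triethylsilyl)peroxy]oct-2-en-7-ynoate | C#C[C@@](OO[Si](CC)(CC)CC)(C)CC/C=C(\C)C(=O)OC
F2 | step 16 | methyl (2S)-2-[(3S,6R)-6-{2-[(1S,6R)-6-(iodomethyl)-2,2-dimethyl-7-oxabicyclo[4.1.0]heptan-1-yl]ethyl}-6-methyl-1,2-dioxan-3-yl]propanoate | IC[C@@]12CCCC(C)(C)[C@]1(CC[C@@]3(C)CC[C@@H]([C@H](C)C(=O)OC)OO3)O2
F3 | step 5 | triethyl{[(3R)-3-methyl-1-[(triethylsilyl)oxy]pent-4-yn-3-yl]peroxy}silane | C#C[C@@](OO[Si](CC)(CC)CC)(C)CCO[Si](CC)(CC)CC
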